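**Plan**

- Numbering: 3,7-dioxabicyclo[3.3.0]octane with C1/C5 at the ring fusion. Ring A is C1–C2–O3–C4–C5 with the 4-hydroxy-3-methoxyphenyl group on C2; ring B is C5–C6–O7–C8–C1 with the 3-hydroxy-4,5-dimethoxyphenyl group on C6.
- Enabling feature: the C1–C5 bond of ring A joins C1, whose neighbour C8 carries O7 (the imprint of an opened terminal epoxide), to C5, whose neighbour C6 is benzylic (the imprint of a cinnamyl alkene). Ring A is therefore a 5-exo radical adduct and ring B a benzylic etherification.
- Retrosynthesis: remove both silyl groups; cut C6–O7 and C1–C5 in one operation back to epoxy cinnamyl ether 13; cut O3–C4 to epoxy alcohol 5 and cinnamyl bromide 12; cut C1–C2 to silylated vanillin and a vinyl Grignard reagent; take the bromide back to 3-hydroxy-4,5-dimethoxybenzaldehyde.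
- Forward: the two aryl fragments are made separately and joined as an ether (step 8); ring A and then ring B close in one flask (step 9); desilylation ends the route.
- Stereochemistry: C2 comes from a Sharpless kinetic resolution with D-(−)-diisopropyl tartrate. C1, C5 and C6 are set relative to C2 in step 9 (2,3-trans and 3,4-cis in ring A, exo aryl on C6), which gives (1R,2S,5R,6S).

Key step: step 9

Remark: the epoxide carbon of 5 and 13 becomes the planar C1 radical in step 9, so its configuration does not reach the product. In SMILES of titanium compounds each C5H5 ring is written as a sigma-bonded cyclopentadienyl group, and C6 of 14 and 15 carries no descriptor because both epimers lead to the same product.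

**Route**

Step 1
Reactants: 1 vanillin
Product: 2 4-[(tert-butyldimethylsilyl)oxy]-3-methoxybenzaldehyde
Conditions: TBSCl, imidazole, DMF, rt
Reagents that add atoms: tert-butyldimethylsilyl chloride (TBSCl), CC(C)(C)[Si](C)(C)Cl
Why: Imidazole-promoted O-silylation of the phenol masks the acidic OH for the Grignard, epoxidation and titanium steps and leaves the aldehyde untouched.

Step 2
Reactants: 2 4-[(tert-butyldimethylsilyl)oxy]-3-methoxybenzaldehyde; 3 vinylmagnesium bromide
Product: 4 racemic 1-{4-[(tert-butyldimethylsilyl)oxy]-3-methoxyphenyl}prop-2-en-1-ol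
Conditions: CH2=CHMgBr, THF, −78 to 0 °C; aq NH4Cl
Reagents that add atoms: vinylmagnesium bromide (3), C=C[Mg]Br
Why: Grignard 1,2-addition to the aldehyde forms the C1–C2 bond and the allylic alcohol that the epoxidation needs; the carbinol is racemic here and the aryl silyl ether is stable to the reagent at low temperature.

Step 3
Reactants: 4 racemic 1-{4-[(tert-butyldimethylsilyl)oxy]-3-methoxyphenyl}prop-2-en-1-ol
Product: 5 (R)-{4-[(tert-butyldimethylsilyl)oxy]-3-methoxyphenyl}[(2S)-oxiran-2-yl]methanol (erythro)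
Conditions: Ti(OiPr)4 (0.2 equiv), D-(−)-diisopropyl tartrate (0.24 equiv), tBuOOH (0.45 equiv), 4 Å MS, CH2Cl2, −20 °C
Reagents that add atoms: tert-butyl hydroperoxide, CC(C)(C)OO
Why: In this Sharpless kinetic-resolution epoxidation the D-(−)-tartrate catalyst should epoxidise the S enantiomer of 4 much faster than the R enantiomer, on the alkene face that gives the erythro epoxy alcohol; the tartrate thus sets C2 (R in 5 only because the priorities change) and the epoxide carbon, while conversion below one half keeps the slow R enantiomer of 4 unreacted for removal by chromatography.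

Step 4
Reactants: 6 3-hydroxy-4,5-dimethoxybenzaldehyde
Product: 7 3-[(tert-butyldimethylsilyl)oxy]-4,5-dimethoxybenzaldehyde
Conditions: TBSCl, imidazole, DMF, rt
Reagents that add atoms: tert-butyldimethylsilyl chloride (TBSCl), CC(C)(C)[Si](C)(C)Cl
Why: The same imidazole-promoted O-silylation protects the ring B phenol with a group that comes off together with the ring A silyl ether at the end.

Step 5
Reactants: 7 3-[(tert-butyldimethylsilyl)oxy]-4,5-dimethoxybenzaldehyde; 8 ethyl (triphenylphosphoranylidene)acetate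
Product: 9 ethyl (2E)-3-{3-[(tert-butyldimethylsilyl)oxy]-4,5-dimethoxyphenyl}prop-2-enoate
Conditions: Ph3P=CHCO2Et, toluene, 80 °C
Reagents that add atoms: ethyl (triphenylphosphoranylidene)acetate (8), CCOC(=O)C=P(c1ccccc1)(c1ccccc1)c1ccccc1
Why: Wittig olefination with a stabilised ylide gives the E enoate under neutral conditions that do not disturb the aryl silyl ether, and so fixes the E geometry of the later C5=C6 alkene.

Step 6
Reactants: 9 ethyl (2E)-3-{3-[(tert-butyldimethylsilyl)oxy]-4,5-dimethoxyphenyl}prop-2-enoate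
Product: 11 (2E)-3-{3-[(tert-butyldimethylsilyl)oxy]-4,5-dimethoxyphenyl}prop-2-en-1-ol, via silylated cinnamaldehyde 10 (not isolated)
Conditions: iBu2AlH (2.5 equiv), CH2Cl2, −78 to 0 °C; aq potassium sodium tartrate (KNaC4H4O6)
Reagents that add atoms: none
Why: Hydride reduction of the enoate with iBu2AlH proceeds 1,2 through the enal to the allylic alcohol without touching the alkene or the silyl ether.

Step 7
Reactants: 11 (2E)-3-{3-[(tert-butyldimethylsilyl)oxy]-4,5-dimethoxyphenyl}prop-2-en-1-ol
Product: 12 (2E)-3-{3-[(tert-butyldimethylsilyl)oxy]-4,5-dimethoxyphenyl}prop-2-en-1-yl bromide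
Conditions: CBr4, PPh3, CH2Cl2, 0 °C; used at once without purification
Reagents that add atoms: carbon tetrabromide, BrC(Br)(Br)Br
Why: The Appel bromination converts the primary allylic alcohol into the bromide under neutral conditions, which suits an acid-sensitive, electron-rich cinnamyl system and keeps the E alkene.

Step 8
Reactants: 5 (R)-{4-[(tert-butyldimethylsilyl)oxy]-3-methoxyphenyl}[(2S)-oxiran-2-yl]methanol; 12 (2E)-3-{3-[(tert-butyldimethylsilyl)oxy]-4,5-dimethoxyphenyl}prop-2-en-1-yl bromide
Product: 13 (2S)-2-[(R)-{4-[(tert-butyldimethylsilyl)oxy]-3-methoxyphenyl}({(2E)-3-{3-[(tert-butyldimethylsilyl)oxy]-4,5-dimethoxyphenyl}prop-2-en-1-yl}oxy)methyl]oxirane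
Conditions: Ag2O (2 equiv), 12 (1.5 equiv), 4 Å MS, CH2Cl2, rt, dark
Reagents that add atoms: none
Why: This Ag2O-promoted Williamson-type O-alkylation forms O3–C4 without a free alkoxide, so Payne rearrangement of the epoxy alcohol and silyl transfer from the phenols are avoided, the alcohol attacks the primary terminus of the silver-activated cinnamyl bromide to keep the conjugated E alkene, and neither stereocentre is touched.

Step 9
Reactants: 13 (2S)-2-[(R)-{4-[(tert-butyldimethylsilyl)oxy]-3-methoxyphenyl}({(2E)-3-{3-[(tert-butyldimethylsilyl)oxy]-4,5-dimethoxyphenyl}prop-2-en-1-yl}oxy)methyl]oxirane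
Product: 16 (1R,2S,5R,6S)-2-{4-[(tert-butyldimethylsilyl)oxy]-3-methoxyphenyl}-6-{3-[(tert-butyldimethylsilyl)oxy]-4,5-dimethoxyphenyl}-3,7-dioxabicyclo[3.3.0]octane, via ring A bis-titanium intermediate 14 (not isolated), via ring A benzylic iodide titanium alkoxide 15 (not isolated)
Conditions: Cp2TiCl2 (2.5 equiv), Zn dust, THF, rt, green Cp2TiCl solution decanted from Zn and added dropwise to 13 in THF, rt; then I2 (1.5 equiv), THF, rt to 50 °C; aq Na2S2O3
Reagents that add atoms: none
Why: Cp2TiCl (trivalent titanium) transfers one electron to the epoxide, which opens at C1–O to the secondary C1 radical with a titanium alkoxide on C8; the radical adds 5-exo-trig to C5 of the E cinnamyl alkene (ring A), a second Cp2TiCl captures the C6 benzylic radical as 14, and iodine converts this into the benzylic iodide 15, whose ionisation, helped by the para-methoxy group, lets the C8 alkoxide close ring B by a 5-exo-tet substitution (C6–O7). The closest known reaction type is the titanocene chloride epoxide-opening radical cyclisation of epoxy cinnamyl ethers finished with iodine to give furofurans. C1 and C5 are set in a chair-like 5-exo transition state with the C2 aryl group pseudo-equatorial, so that C8 on C1 ends trans to the C2 aryl group and cis to the C5 side chain, all relative to the single stereocentre C2 brought in by 13. C6 is set in the ring B closure: the bicyclo[3.3.0] system can only be cis-fused, and the oxygen attacks the flat benzylic cation so that the aryl group ends on the convex (exo) face whichever epimer of the iodide forms. The step needs the epoxide to open toward the more substituted radical, which is the normal sense for Cp2TiCl, and the 5-exo addition to outrun capture of the C1 radical by a second titanium, which the styrene-type acceptor and slow addition of the titanium reagent should secure. Removing the zinc before the iodine is added keeps the benzylic iodide from being reduced.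

Step 10
Reactants: 16 (1R,2S,5R,6S)-2-{4-[(tert-butyldimethylsilyl)oxy]-3-methoxyphenyl}-6-{3-[(tert-butyldimethylsilyl)oxy]-4,5-dimethoxyphenyl}-3,7-dioxabicyclo[3.3.0]octane
Product: 17 (1R,2S,5R,6S)-2-(4-hydroxy-3-methoxyphenyl)-6-(3-hydroxy-4,5-dimethoxyphenyl)-3,7-dioxabicyclo[3.3.0]octane (CNP0324902.1)
Conditions: Bu4NF (2.4 equiv), AcOH (2.4 equiv), THF, 0 °C
Reagents that add atoms: none
Why: Fluoride-induced desilylation frees both phenols in one operation, and the acetic acid buffer protonates the para-phenoxide as it forms so that the C2 benzylic ether is not opened through a quinone methide and no stereocentre is disturbed.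

**Compound list**

1 | vanillin | COc1cc(C=O)ccc1O | starting material
2 | 4-[(tert-butyldimethylsilyl)oxy]-3-methoxybenzaldehyde | COc1cc(C=O)ccc1O[Si](C)(C)C(C)(C)C | intermediate
3 | vinylmagnesium bromide | C=C[Mg]Br | starting material
4 | racemic 1-{4-[(tert-butyldimethylsilyl)oxy]-3-methoxyphenyl}prop-2-en-1-ol | COc1cc(C(O)C=C)ccc1O[Si](C)(C)C(C)(C)C | intermediate
5 | (R)-{4-[(tert-butyldimethylsilyl)oxy]-3-methoxyphenyl}[(2S)-oxiran-2-yl]methanol (erythro) | CC(C)(C)[Si](C)(C)Oc1ccc(cc1OC)[C@@H](O)[C@@H]1CO1 | intermediate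
6 | 3-hydroxy-4,5-dimethoxybenzaldehyde | COc1cc(C=O)cc(O)c1OC | starting material
7 | 3-[(tert-butyldimethylsilyl)oxy]-4,5-dimethoxybenzaldehyde | COc1cc(C=O)cc(O[Si](C)(C)C(C)(C)C)c1OC | intermediate
8 | ethyl (triphenylphosphoranylidene)acetate | CCOC(=O)C=P(c1ccccc1)(c1ccccc1)c1ccccc1 | starting material
9 | ethyl (2E)-3-{3-[(tert-butyldimethylsilyl)oxy]-4,5-dimethoxyphenyl}prop-2-enoate | CCOC(=O)/C=C/c1cc(O[Si](C)(C)C(C)(C)C)c(OC)c(OC)c1 | intermediate
10 | (2E)-3-{3-[(tert-butyldimethylsilyl)oxy]-4,5-dimethoxyphenyl}prop-2-enal | O=C/C=C/c1cc(O[Si](C)(C)C(C)(C)C)c(OC)c(OC)c1 | intermediate (not isolated)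
11 | (2E)-3-{3-[(tert-butyldimethylsilyl)oxy]-4,5-dimethoxyphenyl}prop-2-en-1-ol | OC/C=C/c1cc(O[Si](C)(C)C(C)(C)C)c(OC)c(OC)c1 | intermediate
12 | (2E)-3-{3-[(tert-butyldimethylsilyl)oxy]-4,5-dimethoxyphenyl}prop-2-en-1-yl bromide | BrC/C=C/c1cc(O[Si](C)(C)C(C)(C)C)c(OC)c(OC)c1 | intermediate
13 | (2S)-2-[(R)-{4-[(tert-butyldimethylsilyl)oxy]-3-methoxyphenyl}({(2E)-3-{3-[(tert-butyldimethylsilyl)oxy]-4,5-dimethoxyphenyl}prop-2-en-1-yl}oxy)methyl]oxirane | CC(C)(C)[Si](C)(C)Oc1ccc(cc1OC)[C@@H](OC/C=C/c1cc(O[Si](C)(C)C(C)(C)C)c(OC)c(OC)c1)[C@@H]1CO1 | intermediate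
14 | ring A closed (2,3-trans, 3,4-cis tetrahydrofuran) with Cp2Ti(Cl) on benzylic C6 and Cp2Ti(Cl)–O on C8 (tetravalent titanium at both sites) | CC(C)(C)[Si](C)(C)Oc1ccc(cc1OC)[C@H]1OC[C@H](C([Ti](Cl)(C3C=CC=C3)C3C=CC=C3)c2cc(O[Si](C)(C)C(C)(C)C)c(OC)c(OC)c2)[C@@H]1CO[Ti](Cl)(C1C=CC=C1)C1C=CC=C1 | intermediate (not isolated)
15 | ring A closed (2,3-trans, 3,4-cis tetrahydrofuran) with iodine on benzylic C6 and Cp2Ti(Cl)–O on C8 | CC(C)(C)[Si](C)(C)Oc1ccc(cc1OC)[C@H]1OC[C@H](C(I)c2cc(O[Si](C)(C)C(C)(C)C)c(OC)c(OC)c2)[C@@H]1CO[Ti](Cl)(C1C=CC=C1)C1C=CC=C1 | intermediate (not isolated)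
16 | (1R,2S,5R,6S)-2-{4-[(tert-butyldimethylsilyl)oxy]-3-methoxyphenyl}-6-{3-[(tert-butyldimethylsilyl)oxy]-4,5-dimethoxyphenyl}-3,7-dioxabicyclo[3.3.0]octane | CC(C)(C)[Si](C)(C)Oc1ccc(cc1OC)[C@H]1OC[C@H]2[C@@H]1CO[C@@H]2c1cc(O[Si](C)(C)C(C)(C)C)c(OC)c(OC)c1 | intermediate
17 | (1R,2S,5R,6S)-2-(4-hydroxy-3-methoxyphenyl)-6-(3-hydroxy-4,5-dimethoxyphenyl)-3,7-dioxabicyclo[3.3.0]octane | COc1cc([C@H]2OC[C@H]3[C@@H]2CO[C@@H]3c2cc(O)c(OC)c(OC)c2)ccc1O | target

**Count and risks**

Total steps: 10. Longest linear sequence: 7 steps (6 → 7 → 9 → 11 → 12 → 13 → 16 → 17, steps 4 to 10); the vanillin branch joins after 3 steps.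

Steps most likely to fail:

1. Step 9. The benzylic titanium species may be protonated or reduced before iodine reaches it, which leaves ring B open, or the ring B closure may not favour the exo face cleanly. Fallback, from 13 back to 16: run the same Cp2TiCl cyclisation (Cp2TiCl2, Zn dust, THF, rt) but quench with aq NaH2PO4 and isolate the monocyclic alcohol [(2S,3R,4R)-2-{4-[(tert-butyldimethylsilyl)oxy]-3-methoxyphenyl}-4-{3-[(tert-butyldimethylsilyl)oxy]-4,5-dimethoxybenzyl}oxolan-3-yl]methanol F1. Then close ring B separately by benzylic oxidation with DDQ (CH2Cl2, 4 Å MS, 0 °C). Hydride abstraction at C6 of the more electron-rich, para-methoxy-bearing ring B arene should give the same benzylic cation, which the C8 hydroxyl traps from the convex face to give 16.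

2. Step 8. The electron-rich cinnamyl bromide may ionise and decompose or alkylate at the wrong allylic terminus, and the hindered secondary alcohol may react too slowly. Fallback, from 5 and 7 back to 13: alkylate 5 with allyl bromide (Ag2O, CH2Cl2, rt) to the allyl ether (2S)-2-[(R)-{4-[(tert-butyldimethylsilyl)oxy]-3-methoxyphenyl}(prop-2-en-1-yloxy)methyl]oxirane F2. Convert 7 by Wittig methylenation (Ph3PCH3Br, KOtBu, THF, 0 °C) into the styrene 1-[(tert-butyldimethylsilyl)oxy]-5-ethenyl-2,3-dimethoxybenzene F3. Join F2 and F3 by E-selective cross-metathesis with the second-generation Grubbs catalyst RuCl2(=CHPh)(H2IMes)(PCy3) (CH2Cl2, 40 °C) to give 13; this route needs no cinnamyl bromide.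

3. Step 3. The catalyst may discriminate the enantiomers of this aryl vinyl carbinol too weakly, so that the epoxy alcohol carries too much of the wrong C2 configuration. Fallback, from 4 back to 5: separate resolution from epoxidation. Acylate racemic 4 with immobilised Candida antarctica lipase B and vinyl acetate (hexane, 30 °C). This should convert the R enantiomer into the acetate (R)-1-{4-[(tert-butyldimethylsilyl)oxy]-3-methoxyphenyl}prop-2-en-1-yl acetate F4 and leave the alcohol (S)-1-{4-[(tert-butyldimethylsilyl)oxy]-3-methoxyphenyl}prop-2-en-1-ol F5. After chromatography, epoxidise F5 in the matched sense (Ti(OiPr)4, D-(−)-diisopropyl tartrate, tBuOOH 1.5 equiv, 4 Å MS, CH2Cl2, −20 °C) to give 5.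

Further compounds
F1 | step 9 | [(2S,3R,4R)-2-{4-[(tert-butyldimethylsilyl)oxy]-3-methoxyphenyl}-4-{3-[(tert-butyldimethylsilyl)oxy]-4,5-dimethoxybenzyl}oxolan-3-yl]methanol | CC(C)(C)[Si](C)(C)Oc1ccc(cc1OC)[C@H]1OC[C@H](Cc2cc(O[Si](C)(C)C(C)(C)C)c(OC)c(OC)c2)[C@@H]1CO
F2 | step 8 | (2S)-2-[(R)-{4-[(tert-butyldimethylsilyl)oxy]-3-methoxyphenyl}(prop-2-en-1-yloxy)methyl]oxirane | CC(C)(C)[Si](C)(C)Oc1ccc(cc1OC)[C@@H](OCC=C)[C@@H]1CO1
F3 | step 8 | 1-[(tert-butyldimethylsilyl)oxy]-5-ethenyl-2,3-dimethoxybenzene | C=Cc1cc(O[Si](C)(C)C(C)(C)C)c(OC)c(OC)c1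
F4 | step 3 | (R)-1-{4-[(tert-butyldimethylsilyl)oxy]-3-methoxyphenyl}prop-2-en-1-yl acetate | COc1cc([C@H](OC(C)=O)C=C)ccc1O[Si](C)(C)C(C)(C)C
F5 | step 3 | (S)-1-{4-[(tert-butyldimethylsilyl)oxy]-3-methoxyphenyl}prop-2-en-1-ol | COc1cc([C@@H](O)C=C)ccc1O[Si](C)(C)C(C)(C)C
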